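**Strategy.** The α-methylene-γ-lactone is taken apart across its two bonds to the carbocycle, O1–C7a and C3–C3a (benzofuranone numbering), which leads back to an all-cis cyclohexene-3a,4,7a-triol whose C3a/C7a diol is a cyclic sulfate. In the key step caesium 2-(diethoxyphosphoryl)acetate opens the sulfate at C7a, the carbon remote from the oxygenated C4, and the tethered phosphonate carbanion then displaces the sulfate monoester at C3a; formaldehyde completes the methylene group in the same flask. This double inversion exploits the contiguous C4/C3a/C7a oxygen triad of the cyclohexene ring: one carbinol (C4), set by catalytic asymmetric reduction, is relayed to C3a and C7a by directed dihydroxylation and then inverted to the cis-lactone trans to O4. The side-chain centre is bought as (S)-citronellal.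

Key step: step 10

Remark: the future C4, C3a and C7a are C1, C6 and C5 in 8–10 and C3, C2 and C1 in 11; 8 and 9 are carried as both C6 epimers, which converge in step 6.

Step 1
Reactants: 1 (S)-citronellal; 2 2-(3-chloropropyl)-2-methyl-1,3-dioxolane
Product: 4 (4RS,6S)-6,10-dimethyl-1-(2-methyl-1,3-dioxolan-2-yl)undec-9-en-4-ol, via Grignard reagent 3 (not isolated)
Conditions: Mg, THF, 65 °C (2 to 3); then 1, THF, 0 °C; H2O
Reagents that add atoms: none
Why: Grignard addition to an aldehyde is routine; the new carbinol centre forms as both epimers and is removed in step 2, and the citronellal centre is not touched.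

Step 2
Reactants: 4 (4RS,6S)-6,10-dimethyl-1-(2-methyl-1,3-dioxolan-2-yl)undec-9-en-4-ol
Product: 5 (6S)-6,10-dimethyl-1-(2-methyl-1,3-dioxolan-2-yl)undec-9-en-4-one
Conditions: Dess–Martin periodinane, pyridine, CH2Cl2, 25 °C
Reagents that add atoms: none
Why: Dess–Martin oxidation of a secondary alcohol tolerates the ketal and the alkene, and the methyl-bearing centre is β to the new carbonyl and cannot epimerize.

Step 3
Reactants: 5 (6S)-6,10-dimethyl-1-(2-methyl-1,3-dioxolan-2-yl)undec-9-en-4-one
Product: 7 3-methyl-2-[(2S)-6-methylhept-5-en-2-yl]cyclohex-2-en-1-one, via diketone 6 (not isolated)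
Conditions: 2 M HCl, THF, 25 °C; then KOH, MeOH, 65 °C
Reagents that add atoms: none
Why: Ketal hydrolysis unmasks the 2,6-diketone, whose base-mediated intramolecular aldol condensation should give the more substituted conjugated 2-alkyl-3-methylcyclohexenone under thermodynamic control.

Step 4
Reactants: 7 3-methyl-2-[(2S)-6-methylhept-5-en-2-yl]cyclohex-2-en-1-one
Product: 8 (6RS)-3-methyl-2-[(2S)-6-methylhept-5-en-2-yl]-6-(phenylselanyl)cyclohex-2-en-1-one
Conditions: LiN(i-Pr)2, THF, −78 °C; then PhSeCl, −78 °C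
Reagents that add atoms: phenylselenyl chloride, Cl[Se]c1ccccc1
Why: Kinetic deprotonation of the enone occurs at the α′-CH2 (C6) and the enolate is selenenylated there (α-selenenylation of a ketone enolate); the new centre forms as both epimers and is destroyed in step 6.

Step 5
Reactants: 8 (6RS)-3-methyl-2-[(2S)-6-methylhept-5-en-2-yl]-6-(phenylselanyl)cyclohex-2-en-1-one
Product: 9 (1R,6RS)-3-methyl-2-[(2S)-6-methylhept-5-en-2-yl]-6-(phenylselanyl)cyclohex-2-en-1-ol
Conditions: (R)-1-methyl-3,3-diphenyltetrahydro-1H,3H-pyrrolo[1,2-c][1,3,2]oxazaborole (20 mol %), catecholborane, toluene, −78 °C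
Reagents that add atoms: none
Why: Corey–Bakshi–Shibata reduction delivers hydride under catalyst control with the tetrasubstituted alkenyl carbon as the large group, so both C6 epimers should give the (1R) carbinol (the future C4); catecholborane should not hydroborate the side-chain alkene at −78 °C.

Step 6
Reactants: 9 (1R,6RS)-3-methyl-2-[(2S)-6-methylhept-5-en-2-yl]-6-(phenylselanyl)cyclohex-2-en-1-ol
Product: 10 (1S)-3-methyl-2-[(2S)-6-methylhept-5-en-2-yl]cyclohexa-2,5-dien-1-ol
Conditions: mCPBA (1.0 equiv), CH2Cl2, −78 °C; then i-Pr2NH, −78 to 0 °C; used crude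
Reagents that add atoms: none
Why: Selenide oxidation and selenoxide syn-elimination of a β-hydroxy selenide proceed away from the carbinol carbon and should give the bis-allylic dienol, which is kept cold and basic and used at once because it can lose water to an arene.

Step 7
Reactants: 10 (1S)-3-methyl-2-[(2S)-6-methylhept-5-en-2-yl]cyclohexa-2,5-dien-1-ol
Product: 11 (1S,2S,3R)-5-methyl-4-[(2S)-6-methylhept-5-en-2-yl]cyclohex-4-ene-1,2,3-triol
Conditions: OsO4 (1.05 equiv), TMEDA, CH2Cl2, −78 °C; then aq. Na2SO3, THF, 60 °C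
Reagents that add atoms: osmium tetroxide, O=[Os](=O)(=O)=O
Why: Hydroxyl-directed dihydroxylation: the OsO4–TMEDA complex is hydrogen-bonded by the allylic hydroxyl and should add to the disubstituted C5=C6 alkene on the hydroxyl face, setting both new carbinol centres (future C3a and C7a) cis to the existing one in one event, while the hindered tetrasubstituted and the undirected side-chain alkenes react more slowly.

Step 8
Reactants: 11 (1S,2S,3R)-5-methyl-4-[(2S)-6-methylhept-5-en-2-yl]cyclohex-4-ene-1,2,3-triol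
Product: 12 (3aR,4R,7aS)-4-hydroxy-6-methyl-5-[(2S)-6-methylhept-5-en-2-yl]-3a,4,7,7a-tetrahydro-1,3,2-benzodioxathiole 2,2-dioxide
Conditions: 1,1′-sulfonyldiimidazole (1.05 equiv), NaH (2.1 equiv), THF, −40 to 0 °C
Reagents that add atoms: 1,1′-sulfonyldiimidazole, O=S(=O)(n1ccnc1)n1ccnc1
Why: Cyclic sulfate formation from a 1,2-diol: the least hindered alkoxide (O1 of 11, next to the ring CH2) should be sulfonylated first and the neighbouring cis O2 should close the five-membered ring, leaving the hindered allylic hydroxyl free; no stereocentre is touched.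

Step 9
Reactants: 12 (3aR,4R,7aS)-4-hydroxy-6-methyl-5-[(2S)-6-methylhept-5-en-2-yl]-3a,4,7,7a-tetrahydro-1,3,2-benzodioxathiole 2,2-dioxide; 13 3-methylbutanoic acid
Product: 14 (3aR,4R,7aS)-6-methyl-5-[(2S)-6-methylhept-5-en-2-yl]-2,2-dioxo-3a,4,7,7a-tetrahydro-1,3,2-benzodioxathiol-4-yl 3-methylbutanoate
Conditions: N,N′-dicyclohexylcarbodiimide, 4-(dimethylamino)pyridine (cat.), CH2Cl2, 0 °C
Reagents that add atoms: none
Why: Steglich esterification acylates the remaining hindered allylic alcohol with retention, and the cyclic sulfate should tolerate these conditions at 0 °C.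

Step 10
Reactants: 14 (3aR,4R,7aS)-6-methyl-5-[(2S)-6-methylhept-5-en-2-yl]-2,2-dioxo-3a,4,7,7a-tetrahydro-1,3,2-benzodioxathiol-4-yl 3-methylbutanoate; 15 2-(diethoxyphosphoryl)acetic acid
Product: 18 (3aR,4S,7aR)-6-methyl-5-[(2S)-6-methylhept-5-en-2-yl]-3-methylidene-2-oxo-2,3,3a,4,7,7a-hexahydro-1-benzofuran-4-yl 3-methylbutanoate, via sulfate monoester 16 (not isolated), via phosphono lactone 17 (not isolated)
Conditions: Cs2CO3 (2.5 equiv), DMF, 0 to 25 °C, then 60 °C; then paraformaldehyde, 25 °C
Reagents that add atoms: formaldehyde (from paraformaldehyde), C=O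
Why: Proposed new method: the caesium carboxylate of 15 opens the cyclic sulfate by SN2 at C7a to give 16, Cs2CO3 then forms the phosphonate-stabilized carbanion, which displaces the sulfate monoester at C3a from the opposite face to give 17, and 17 undergoes Horner–Wadsworth–Emmons olefination with formaldehyde. The closest known reaction types are the carboxylate ring-opening of 1,2-cyclic sulfates, the intramolecular displacement of the resulting sulfate monoester by a stabilized carbanion (as in malonate cyclopropanations of cyclic sulfates) and the phosphonate route to α-methylene lactones. The lactone ring closes 5-exo-tet at C3a, and the carbanion is stabilized by the exocyclic phosphoryl group so that the ring ester need not stay in the enolate plane. Both new stereocentres (C7a and C3a) arise by inversion of the cis-diol carbons, so O1 and C3 should end up cis to each other and trans to the C4 ester without any further control element. The step needs first attack at C7a, which the neighbouring acyloxy-bearing C4 should secure by shielding and deactivating C3a, and C-alkylation rather than O-alkylation or elimination in the ring closure, which the soft phosphonate carbanion in DMF should favour.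

Step 11
Reactants: 18 (3aR,4S,7aR)-6-methyl-5-[(2S)-6-methylhept-5-en-2-yl]-3-methylidene-2-oxo-2,3,3a,4,7,7a-hexahydro-1-benzofuran-4-yl 3-methylbutanoate
Product: 19 (3aR,4S,7aR)-6-methyl-3-methylidene-2-oxo-5-[(2S)-5-oxopentan-2-yl]-2,3,3a,4,7,7a-hexahydro-1-benzofuran-4-yl 3-methylbutanoate
Conditions: OsO4 (2 mol %), NaIO4, 2,6-lutidine, dioxane–H2O (3:1), 25 °C
Reagents that add atoms: sodium periodate, [Na+].[O-]I(=O)(=O)=O
Why: Lemieux–Johnson oxidation should cleave the electron-rich trisubstituted side-chain alkene in preference to the hindered tetrasubstituted ring alkene and the electron-poor α-methylene lactone.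

Step 12
Reactants: 19 (3aR,4S,7aR)-6-methyl-3-methylidene-2-oxo-5-[(2S)-5-oxopentan-2-yl]-2,3,3a,4,7,7a-hexahydro-1-benzofuran-4-yl 3-methylbutanoate
Product: 20 (3aR,4S,7aR)-5-[(2S)-5-hydroxypentan-2-yl]-6-methyl-3-methylidene-2-oxo-2,3,3a,4,7,7a-hexahydro-1-benzofuran-4-yl 3-methylbutanoate
Conditions: NaBH4, CeCl3·7H2O, MeOH, −78 °C
Reagents that add atoms: none
Why: Luche reduction should reduce the aldehyde at low temperature much faster than it touches the α-methylene lactone or the esters.

**Compound list**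

1 | (S)-citronellal, (3S)-3,7-dimethyloct-6-enal | O=CC[C@@H](C)CCC=C(C)C | starting material
2 | 2-(3-chloropropyl)-2-methyl-1,3-dioxolane | CC1(CCCCl)OCCO1 | starting material
3 | [3-(2-methyl-1,3-dioxolan-2-yl)propyl]magnesium chloride | CC1(CCC[Mg]Cl)OCCO1 | intermediate
4 | (4RS,6S)-6,10-dimethyl-1-(2-methyl-1,3-dioxolan-2-yl)undec-9-en-4-ol | CC1(CCCC(O)C[C@@H](C)CCC=C(C)C)OCCO1 | intermediate
5 | (6S)-6,10-dimethyl-1-(2-methyl-1,3-dioxolan-2-yl)undec-9-en-4-one | CC1(CCCC(=O)C[C@@H](C)CCC=C(C)C)OCCO1 | intermediate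
6 | (8S)-8,12-dimethyltridec-11-ene-2,6-dione | CC(=O)CCCC(=O)C[C@@H](C)CCC=C(C)C | intermediate
7 | 3-methyl-2-[(2S)-6-methylhept-5-en-2-yl]cyclohex-2-en-1-one | CC1=C([C@@H](C)CCC=C(C)C)C(=O)CCC1 | intermediate
8 | (6RS)-3-methyl-2-[(2S)-6-methylhept-5-en-2-yl]-6-(phenylselanyl)cyclohex-2-en-1-one | CC1=C([C@@H](C)CCC=C(C)C)C(=O)C([Se]c2ccccc2)CC1 | intermediate
9 | (1R,6RS)-3-methyl-2-[(2S)-6-methylhept-5-en-2-yl]-6-(phenylselanyl)cyclohex-2-en-1-ol | CC1=C([C@@H](C)CCC=C(C)C)[C@@H](O)C([Se]c2ccccc2)CC1 | intermediate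
10 | (1S)-3-methyl-2-[(2S)-6-methylhept-5-en-2-yl]cyclohexa-2,5-dien-1-ol | CC1=C([C@@H](C)CCC=C(C)C)[C@@H](O)C=CC1 | intermediate
11 | (1S,2S,3R)-5-methyl-4-[(2S)-6-methylhept-5-en-2-yl]cyclohex-4-ene-1,2,3-triol (all-cis) | CC1=C([C@@H](C)CCC=C(C)C)[C@@H](O)[C@@H](O)[C@@H](O)C1 | intermediate
12 | (3aR,4R,7aS)-4-hydroxy-6-methyl-5-[(2S)-6-methylhept-5-en-2-yl]-3a,4,7,7a-tetrahydro-1,3,2-benzodioxathiole 2,2-dioxide (all three ring oxygens cis) | CC1=C([C@@H](C)CCC=C(C)C)[C@@H](O)[C@H]2OS(=O)(=O)O[C@H]2C1 | intermediate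
13 | 3-methylbutanoic acid (isovaleric acid) | CC(C)CC(=O)O | starting material
14 | (3aR,4R,7aS)-6-methyl-5-[(2S)-6-methylhept-5-en-2-yl]-2,2-dioxo-3a,4,7,7a-tetrahydro-1,3,2-benzodioxathiol-4-yl 3-methylbutanoate | CC1=C([C@@H](C)CCC=C(C)C)[C@@H](OC(=O)CC(C)C)[C@H]2OS(=O)(=O)O[C@H]2C1 | intermediate
15 | 2-(diethoxyphosphoryl)acetic acid | CCOP(=O)(CC(=O)O)OCC | starting material
16 | caesium 6-[2-(diethoxyphosphoryl)acetoxy]-4-methyl-2-(3-methylbutanoyloxy)-3-[(2S)-6-methylhept-5-en-2-yl]cyclohex-3-en-1-yl sulfate (O1 and O2 cis; O6 trans to both) | CC1=C([C@@H](C)CCC=C(C)C)[C@@H](OC(=O)CC(C)C)[C@@H](OS(=O)(=O)[O-])[C@H](OC(=O)CP(=O)(OCC)OCC)C1.[Cs+] | intermediate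
17 | (3aR,4S,7aR)-3-(diethoxyphosphoryl)-6-methyl-5-[(2S)-6-methylhept-5-en-2-yl]-2-oxo-2,3,3a,4,7,7a-hexahydro-1-benzofuran-4-yl 3-methylbutanoate (both C3 epimers) | CC1=C([C@@H](C)CCC=C(C)C)[C@@H](OC(=O)CC(C)C)[C@@H]2C(P(=O)(OCC)OCC)C(=O)O[C@@H]2C1 | intermediate
18 | (3aR,4S,7aR)-6-methyl-5-[(2S)-6-methylhept-5-en-2-yl]-3-methylidene-2-oxo-2,3,3a,4,7,7a-hexahydro-1-benzofuran-4-yl 3-methylbutanoate | CC1=C([C@@H](C)CCC=C(C)C)[C@@H](OC(=O)CC(C)C)[C@@H]2C(=C)C(=O)O[C@@H]2C1 | intermediate
19 | (3aR,4S,7aR)-6-methyl-3-methylidene-2-oxo-5-[(2S)-5-oxopentan-2-yl]-2,3,3a,4,7,7a-hexahydro-1-benzofuran-4-yl 3-methylbutanoate | CC1=C([C@@H](C)CCC=O)[C@@H](OC(=O)CC(C)C)[C@@H]2C(=C)C(=O)O[C@@H]2C1 | intermediate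
20 | (3aR,4S,7aR)-5-[(2S)-5-hydroxypentan-2-yl]-6-methyl-3-methylidene-2-oxo-2,3,3a,4,7,7a-hexahydro-1-benzofuran-4-yl 3-methylbutanoate | CC1=C([C@@H](C)CCCO)[C@@H](OC(=O)CC(C)C)[C@@H]2C(=C)C(=O)O[C@@H]2C1 | target

Total steps: 12. Longest linear sequence: 12 steps (1 or 2 to 20).

**Steps most likely to fail**

Step 10 (Proposed new method). After the carboxylate opening, the phosphonate carbanion may alkylate on oxygen to a ketene acetal, or the sulfate monoester may be lost by base-induced elimination, in place of C-alkylation at C3a. The fallback uses known chemistry and runs from 14 to 18. Compound 14 is opened with caesium 2-(diethoxyphosphoryl)acetate alone and the sulfate monoester is hydrolysed with catalytic H2SO4 in wet THF to the hydroxy phosphonoacetate F1. Dess–Martin oxidation of the free carbinol gives the keto phosphonoacetate F2. Intramolecular Horner–Wadsworth–Emmons reaction (LiCl, DBU, MeCN) closes the butenolide F3. Conjugate reduction with LiBH(s-Bu)3 at −78 °C, expected on the face of H7a to give the cis ring fusion, and trapping of the enolate with dimethylmethylideneammonium iodide give the Mannich base F4. Quaternization with MeI and elimination with NaHCO3 return to 18.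

Step 6. The bis-allylic dienol may aromatize by loss of water during the selenoxide elimination or on handling. The fallback avoids any ring that holds two C=C bonds next to a carbinol and runs from 1 to 11. Compound 1 is condensed with cyclohexylamine to the imine F5. Metalation with LiN(i-Pr)2, addition to acetone and hydrolysis with dehydration in aqueous oxalic acid (directed aldol condensation) give the enal F6. Me3SiOTf and Et3N give the (1E)-dienol silyl ether F7. Endo Diels–Alder reaction with vinylene carbonate at 160 °C gives the all-cis carbonate F8. The side-chain centre is not expected to control the diene face, so F8 would form together with the carbonate of opposite ring configuration F9 and must be separated from it. K2CO3 in MeOH removes the carbonate and the silyl group from F8 and returns to 11.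

Step 8. Sulfation may take place across the wrong pair of cis hydroxyls (O2/O3 of 11), or the allylic carbinol may be sulfonylated and ionize. The fallback protects before acylating and runs from 11 to 14. Thermodynamic ketalization with 2,2-dimethoxypropane and camphorsulfonic acid should place the acetonide on the less hindered O1/O2 pair and give the acetonide alcohol F10. Esterification as in step 9 gives the acetonide ester F11. Aqueous AcOH at 40 °C frees the diol ester F12. SO2Cl2 and Et3N in CH2Cl2 at −78 °C close the cyclic sulfate 14 without the strongly basic conditions that would let the ester migrate.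

**Further compounds**

F1 | step 10 | 6-hydroxy-3-methyl-5-(3-methylbutanoyloxy)-4-[(2S)-6-methylhept-5-en-2-yl]cyclohex-3-en-1-yl 2-(diethoxyphosphoryl)acetate (O5 and O6 cis; O1 trans to both) | CC1=C([C@@H](C)CCC=C(C)C)[C@@H](OC(=O)CC(C)C)[C@@H](O)[C@H](OC(=O)CP(=O)(OCC)OCC)C1
F2 | step 10 | 3-methyl-5-(3-methylbutanoyloxy)-4-[(2S)-6-methylhept-5-en-2-yl]-6-oxocyclohex-3-en-1-yl 2-(diethoxyphosphoryl)acetate (O1 and O5 trans) | CC1=C([C@@H](C)CCC=C(C)C)[C@@H](OC(=O)CC(C)C)C(=O)[C@H](OC(=O)CP(=O)(OCC)OCC)C1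
F3 | step 10 | 6-methyl-5-[(2S)-6-methylhept-5-en-2-yl]-2-oxo-2,4,7,7a-tetrahydro-1-benzofuran-4-yl 3-methylbutanoate (butenolide; O4 and the O1–C7a bond on opposite faces) | CC1=C([C@@H](C)CCC=C(C)C)[C@@H](OC(=O)CC(C)C)C2=CC(=O)O[C@@H]2C1
F4 | step 10 | (3aR,4S,7aR)-3-[(dimethylamino)methyl]-6-methyl-5-[(2S)-6-methylhept-5-en-2-yl]-2-oxo-2,3,3a,4,7,7a-hexahydro-1-benzofuran-4-yl 3-methylbutanoate (both C3 epimers) | CC1=C([C@@H](C)CCC=C(C)C)[C@@H](OC(=O)CC(C)C)[C@@H]2C(CN(C)C)C(=O)O[C@@H]2C1
F5 | step 6 | (3S)-N-cyclohexyl-3,7-dimethyloct-6-en-1-imine | C1CCCCC1N=CC[C@@H](C)CCC=C(C)C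
F6 | step 6 | 3-methyl-2-[(2S)-6-methylhept-5-en-2-yl]but-2-enal | O=CC(=C(C)C)[C@@H](C)CCC=C(C)C
F7 | step 6 | trimethyl{[(1E)-3-methyl-2-[(2S)-6-methylhept-5-en-2-yl]buta-1,3-dien-1-yl]oxy}silane | C=C(C)/C(=C/O[Si](C)(C)C)[C@@H](C)CCC=C(C)C
F8 | step 6 | all-cis 6-methyl-5-[(2S)-6-methylhept-5-en-2-yl]-4-(trimethylsilyloxy)-3a,4,7,7a-tetrahydro-1,3-benzodioxol-2-one (ring configuration of 11) | CC1=C([C@@H](C)CCC=C(C)C)[C@@H](O[Si](C)(C)C)[C@H]2OC(=O)O[C@H]2C1
F9 | step 6 | all-cis 6-methyl-5-[(2S)-6-methylhept-5-en-2-yl]-4-(trimethylsilyloxy)-3a,4,7,7a-tetrahydro-1,3-benzodioxol-2-one (opposite ring configuration) | CC1=C([C@@H](C)CCC=C(C)C)[C@H](O[Si](C)(C)C)[C@@H]2OC(=O)O[C@@H]2C1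
F10 | step 8 | all-cis 2,2,6-trimethyl-5-[(2S)-6-methylhept-5-en-2-yl]-3a,4,7,7a-tetrahydro-1,3-benzodioxol-4-ol | CC1=C([C@@H](C)CCC=C(C)C)[C@@H](O)[C@H]2OC(C)(C)O[C@H]2C1
F11 | step 8 | all-cis 2,2,6-trimethyl-5-[(2S)-6-methylhept-5-en-2-yl]-3a,4,7,7a-tetrahydro-1,3-benzodioxol-4-yl 3-methylbutanoate | CC1=C([C@@H](C)CCC=C(C)C)[C@@H](OC(=O)CC(C)C)[C@H]2OC(C)(C)O[C@H]2C1
F12 | step 8 | all-cis 5,6-dihydroxy-3-methyl-2-[(2S)-6-methylhept-5-en-2-yl]cyclohex-2-en-1-yl 3-methylbutanoate | CC1=C([C@@H](C)CCC=C(C)C)[C@@H](OC(=O)CC(C)C)[C@@H](O)[C@@H](O)C1
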